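## The problem

Atom labels (C2 to C8a, C1' to C6') are those of the flavone and are kept for the open-chain and pyranone intermediates.

The target is a flavone without any stereocenter, so nothing has to be controlled in space. What has to be controlled is which of the seven oxygen atoms on the two benzene rings is methylated and which is free. Ring A carries a free hydroxyl at C5 beside methoxyls at C6 and C7. Ring B carries three contiguous methoxyls at C2', C3', C4' and a free hydroxyl at C6', so C2 is flanked by two ortho substituents. Only the C5 hydroxyl could be freed at the end by demethylation (the peri carbonyl helps there); the C6' oxygen must travel as an ether that is distinct from methyl. That C6' hydroxyl is also the sensitive point: once free, acid or a Lewis acid can reopen the pyranone and let it re-close onto ring B, so every diketone intermediate needs this oxygen capped and the last step must be neutral. Ring C can close onto a phloroglucinol-type ring A through either ortho oxygen and must be steered to the C8a oxygen. The enabling feature is that C4, C5, C7 and C8a carry oxygen on alternate carbons, with one extra methoxyl on C6: this is a linear poly-β-carbonyl chain ending in an ester. It can fold into ring A by joining C4a to C8a, and its C2–C5 segment can be stored as a 4-pyranone until then.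

## Retrosynthesis

**Benzyl ether and C7 methyl (16 ⇐ 15 ⇐ 14).** The O–CH2Ph bond at C6' and the O–CH3 bond at C7 are cut first. Benzyl is removed by neutral hydrogenolysis, which avoids the acid-induced ring reopening described above. The C7 methyl is cut next because in 14 the C7 hydroxyl is the only phenol not tied into the chelate with C4=O, so it can be methylated selectively. Precursor 14 is simply the product of closing ring C onto a phloroglucinol. The forward steps must discriminate 7-OH from 5-OH and leave the C2=C3 bond intact.

**Ring C (14 ⇐ 13).** The O1–C2 bond is cut, giving the 2-hydroxyaryl 1,3-diketone 13. Cutting O1–C8a instead would require a ring A with a leaving group or an oxidizable position at C8a, which the folding route does not supply. The forward cyclodehydration must go through the C8a oxygen and not the C5 oxygen, under acid mild enough for the benzyl ether.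

**Ring A (13 ⇐ 12 ⇐ 11).** The C4a–C8a bond is cut. Cutting C4–C4a (acylation of a preformed tetraoxygenated benzene) would need three ring hydroxyls differentiated beforehand. Cutting C4a–C8a gives the open tetraketo ester 12, in which every oxygen is placed by a building block. Chain 12 is not handled as such; it is stored as the 4-pyranone β-keto ester 11, which is stable and has one racemic center that disappears on aromatization. The forward reaction must choose Claisen closure over the aldol closures available to the same chain.

**Side chain (11 ⇐ 8 + 9 via 10; 8 ⇐ 7).** The C7–C8 bond is cut to the acid 8 and potassium methyl malonate 9, then the C6–C7 bond to the pyranone 7 and CO2. A single acylation of the lateral anion with a malonyl chloride would make both bonds at once, but it pairs a carbanion with an acidic acid chloride. Two steps of standard reactivity are preferred, and the one-step version is kept as a fallback. The forward steps need lateral deprotonation at the methoxymethyl group and cold handling of 8.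

**Pyranone (7 ⇐ 6 ⇐ 4 + 5).** The ring O–C5 bond is cut to the triketone 6, then the C4a–C5 bond to the diketone 4 and methyl methoxyacetate 5. Ester 5 delivers C5, C6 and the C6 methoxyl, so this oxygen is fixed before ring A exists. The forward steps need acylation of the diketone dianion at its terminal carbon and a ring closure that spares the benzyl ether.

**Ring B ketone (4 ⇐ 3 ⇐ 2 ⇐ 1).** The C3–C4 bond is cut (Claisen with ethyl acetate), then the benzyl ether, then the C1'–C2 bond (C-acetylation). Phenol 1 has two equivalent ortho positions and a blocked para position, so ring B's substitution pattern follows without any regiochemical question.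

## Roads not taken

**Alternative 1: ring B by chromium carbene benzannulation.**
- Cut: three bonds of ring B (C2'–C3', C1'–C6', C5'–C6').
- Forward key step: a Dötz reaction between 5,6,7-trimethoxy-2-(methoxyethynyl)-4H-chromen-4-one A2, the zerovalent chromium carbene complex pentacarbonyl[methoxy(1-methoxyethenyl)carbene]chromium A3 and one CO ligand. It would give 6'-hydroxy-5,6,7,2',3',4'-hexamethoxyflavone A1; chelation-controlled cleavage of the 5-O-methyl group would then give 16.
- Merits: the C6' hydroxyl comes from CO and is therefore free and distinct from every methoxyl without a protecting group. The sequence after ring construction is a single step.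
- Weak points: A2 is a push–pull ynol ether on a vinylogous ester, a class that is hard to make and prone to hydration. Acceptor-substituted and heteroatom-substituted alkynes are the cases where benzannulation regiochemistry and chemoselectivity (cyclobutenones, furans) are least reliable. A1 is a hydroquinone monoether released as a Cr(CO)3 complex, so oxidative demetalation risks quinone formation. Chromium is used stoichiometrically. The final Lewis acid step acts on a flavone with a free C6' hydroxyl.
- Comparison: this road is better in needing no protecting group on O6', which the chosen plan must carry through ten steps. The chosen plan sets against it that every one of its partners belongs to a known compound class and every step to a known reaction type.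

**Alternative 2: oxidative ring C closure through a ring A ortho-quinone.**
- Cut: the O1–C8a bond.
- Forward key step: Ag2O would oxidize the catechol diketone 1-[2-(benzyloxy)-4,5,6-trimethoxyphenyl]-3-(2,3-dihydroxy-4-methoxyphenyl)propane-1,3-dione A4 to its ortho-quinone A5. The enol oxygen on C2 would add to C8a (6-endo conjugate addition) and tautomerization would give 6'-(benzyloxy)-5,6-dihydroxy-7,2',3',4'-tetramethoxyflavone A6. Methylation of the unchelated C6 hydroxyl would lead to 15 and hydrogenolysis to 16.
- Merits: ring C can close in only one direction, and ring A comes from a simple pyrogallol-type ketone. The sequence is shorter than the chosen one.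
- Weak points: closing a flavone by adding a diketone enol to an ortho-quinone has little precedent. A5 combines a strong electrophile with an acidic diketone, which invites intermolecular addition. A6 is itself a catechol that is more electron-rich than A4, so over-oxidation and redox exchange with A5 are expected.
- Comparison: in regiochemical certainty of ring C this road is better than step 9 of the chosen plan, which rests on a bias between two ortho hydroxyls. The chosen plan sets against it that it contains no oxidation at the polyphenol stage and that its critical selectivity (Claisen against aldol) has close precedent.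

**Alternative 3: three-component carbonylative annulation.**
- Cut: C4a–C4, C4–C3 and O1–C2.
- Forward key step: 2-iodo-3,4,5-trimethoxyphenol A7 (one iodination from 1), carbon monoxide and 1-(benzyloxy)-2-ethynyl-3,4,5-trimethoxybenzene A8 would combine under PdCl2(PPh3)2 and Et2NH to give 2-[2-(benzyloxy)-4,5,6-trimethoxyphenyl]-5,6,7-trimethoxy-4H-chromen-4-one A9. Selective 5-O-demethylation and hydrogenolysis would finish.
- Merits: this is the most convergent road. Both rings derive from phenol 1, the regiochemistry is fixed by the position of iodine, and the reaction type is established for flavones.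
- Weak points: the aryl iodide is electron-rich and doubly ortho-substituted and the alkyne is doubly ortho-substituted, so oxidative addition and CO insertion must outrun direct coupling to a benzofuran and 5-exo closure to an aurone. The free C5 hydroxyl must then be made by Lewis acid demethylation in a molecule with five other methyl ethers and a benzyl ether.
- Comparison: in step count and in weight of precedent this road is ahead of the chosen plan, and the fallback for the key step below leads to the same flavone A9. The chosen plan sets against it that the C5 hydroxyl is born free, so no late demethylation is needed, and that ring A's oxygen pattern is written by the acyclic building blocks and can be varied through the acylating ester.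

Key step: step 8

Assumption: the methoxy-bearing carbon of 8, 10, 11 and 12 is formed racemic; it becomes the sp2 carbon C6 of ring A, so no enantiocontrol is planned.

## Route

Step 1
Reactants: 1 3,4,5-trimethoxyphenol
Product: 2 1-(2-hydroxy-4,5,6-trimethoxyphenyl)ethan-1-one
Conditions: AcOH, BF3·OEt2 (co-solvent), 90 °C; H2O work-up
Reagents that add atoms: acetic acid, CC(=O)O
Why: Friedel–Crafts C-acetylation of a phenol promoted by BF3 (by way of the aryl acetate and a Fries-type shift); the two positions ortho to the hydroxyl of 1 are equivalent and the para position is occupied, so only one ketone can form, and its boron chelate resists a second acylation.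

Step 2
Reactants: 2 1-(2-hydroxy-4,5,6-trimethoxyphenyl)ethan-1-one
Product: 3 1-[2-(benzyloxy)-4,5,6-trimethoxyphenyl]ethan-1-one
Conditions: BnBr, K2CO3, DMF, 60 °C
Reagents that add atoms: benzyl bromide, BrCc1ccccc1
Why: Williamson etherification; the hydroxyl is hydrogen-bonded to the ketone, hence the polar solvent and gentle heat. Benzyl is chosen because it should withstand the strong bases and mild acids of steps 3 to 10 and leaves by neutral hydrogenolysis.

Step 3
Reactants: 3 1-[2-(benzyloxy)-4,5,6-trimethoxyphenyl]ethan-1-one
Product: 4 1-[2-(benzyloxy)-4,5,6-trimethoxyphenyl]butane-1,3-dione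
Conditions: NaH (2.5 equiv), EtOAc, THF, 0 °C → reflux; aq. HCl
Reagents that add atoms: ethyl acetate, CCOC(C)=O
Why: Crossed Claisen condensation of the methyl ketone enolate with ethyl acetate, driven by formation of the stable diketonate; the ester self-condensation product is removed on work-up and chromatography.

Step 4
Reactants: 4 1-[2-(benzyloxy)-4,5,6-trimethoxyphenyl]butane-1,3-dione; 5 methyl 2-methoxyacetate
Product: 6 1-[2-(benzyloxy)-4,5,6-trimethoxyphenyl]-6-methoxyhexane-1,3,5-trione
Conditions: LiN(iPr)2 (2.1 equiv per 4), THF, −78 → 0 °C; 5 (0.5 equiv per 4), 0 °C; aq. HCl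
Reagents that add atoms: none
Why: Acylation of a 1,3-diketone dianion at its terminal carbon by an ester: the second deprotonation takes place at the methyl group and this more reactive carbanion attacks the ester. A second equivalent of dianion takes up the acidic proton of the triketone, and unchanged 4 is recovered.

Step 5
Reactants: 6 1-[2-(benzyloxy)-4,5,6-trimethoxyphenyl]-6-methoxyhexane-1,3,5-trione
Product: 7 2-[2-(benzyloxy)-4,5,6-trimethoxyphenyl]-6-(methoxymethyl)-4H-pyran-4-one
Conditions: TsOH·H2O (cat.), toluene, reflux, Dean–Stark
Reagents that add atoms: none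
Why: Acid-catalysed cyclodehydration of a 1,3,5-triketone to a 4-pyranone: a terminal enol oxygen adds to the carbonyl at the other end and water is lost. Catalytic TsOH with azeotropic water removal should spare the benzyl ether, which cold concentrated H2SO4 might not.

Step 6
Reactants: 7 2-[2-(benzyloxy)-4,5,6-trimethoxyphenyl]-6-(methoxymethyl)-4H-pyran-4-one
Product: 8 rac-2-{6-[2-(benzyloxy)-4,5,6-trimethoxyphenyl]-4-oxo-4H-pyran-2-yl}-2-methoxyacetic acid
Conditions: LiN(iPr)2 (1.1 equiv), THF, −78 °C; CO2 (gas, excess), −78 → −20 °C; cold aq. HCl to pH 3
Reagents that add atoms: carbon dioxide, O=C=O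
Why: Lateral metalation of a 2-alkyl-4-pyranone followed by carboxylation: the CH2 group is a vinylogous α-position of the pyranone carbonyl, further acidified by the methoxyl, and the dienolate reacts with CO2 at the exocyclic carbon. Excess CO2 and cold acidification limit proton transfer and decarboxylation; the new stereocenter is formed racemic and is of no consequence.

Step 7
Reactants: 8 rac-2-{6-[2-(benzyloxy)-4,5,6-trimethoxyphenyl]-4-oxo-4H-pyran-2-yl}-2-methoxyacetic acid; 9 potassium methyl malonate (KO2CCH2CO2Me)
Product: 11 rac-methyl 4-{6-[2-(benzyloxy)-4,5,6-trimethoxyphenyl]-4-oxo-4H-pyran-2-yl}-4-methoxy-3-oxobutanoate, via acyl imidazolide 10 (not isolated)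
Conditions: 1,1'-carbonyldiimidazole, THF, rt; then 9, MgCl2, Et3N, MeCN, rt → 40 °C; aq. HCl
Reagents that add atoms: 1,1'-carbonyldiimidazole, O=C(n1ccnc1)n1ccnc1 (its imidazolyl group is in 10 only; 11 takes its new atoms from 9)
Why: Masamune–Brooks two-carbon homologation: the acyl imidazolide is C-acylated by the magnesium enolate of the malonate half ester under nearly neutral conditions and decarboxylation gives the β-keto ester. This is the standard method for acids that carry an acidic α-hydrogen.

Step 8
Reactants: 11 rac-methyl 4-{6-[2-(benzyloxy)-4,5,6-trimethoxyphenyl]-4-oxo-4H-pyran-2-yl}-4-methoxy-3-oxobutanoate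
Product: 13 1-[2-(benzyloxy)-4,5,6-trimethoxyphenyl]-3-(2,4,6-trihydroxy-3-methoxyphenyl)propane-1,3-dione, via open-chain tetraketo ester 12 (not isolated)
Conditions: KOH (1 M, 6 equiv), MeOH–H2O 4:1, N2, 0 °C → rt; then aq. HCl, 0 °C
Reagents that add atoms: water (delivered as hydroxide), O
Why: Hydroxide adds to the pyranone at C5 (C2 is screened by the doubly ortho-substituted aryl group), the ring C5–O bond breaks, and the chain is set free as the polyenolate of the tetraketo ester 12. The carbanion at C4a, flanked by the C4 and C5 carbonyls, attacks the ester carbon C8a, methoxide leaves, and the resulting 2-acylcyclohexane-1,3,5-trione enolizes to the aromatic triol 13, so the C4a–C8a bond and ring A are made in one event. The closest known reaction type is the base-induced opening of 4-pyranone-masked polyketones combined with the Claisen cyclization of 3,5,7-triketo esters to acylphloroglucinols, the laboratory counterpart of chalcone synthase folding. Ring A closes in a 6-exo-trig Dieckmann-type mode. No stereocenter is formed, and the racemic methoxy-bearing carbon of 11 becomes the sp2 carbon C6. The selectivity needed is Claisen closure in preference to the aldol closures of C8 onto C4 and of C3 onto C7 and to saponification of the ester: in excess strong base every ketone is part of an enolate and a poor acceptor, the aryl ketone C2 is shielded by its two ortho substituents, and the ester carbonyl, whose neighbouring enolate keeps its charge on the C7 oxygen, remains the best electrophile within reach of C4a. Aromatization and deprotonation of the phloroglucinol should make the closure irreversible, and the benzyl and methyl ethers are inert to cold aqueous-methanolic KOH under N2.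

Step 9
Reactants: 13 1-[2-(benzyloxy)-4,5,6-trimethoxyphenyl]-3-(2,4,6-trihydroxy-3-methoxyphenyl)propane-1,3-dione
Product: 14 2-[2-(benzyloxy)-4,5,6-trimethoxyphenyl]-5,7-dihydroxy-6-methoxy-4H-chromen-4-one
Conditions: NaOAc, AcOH, 100 °C
Reagents that add atoms: none
Why: Acid-catalysed cyclodehydration of a 2-hydroxyaryl 1,3-diketone, the closing stage of a Baker–Venkataraman flavone synthesis. The C5 hydroxyl, buttressed by the C6 methoxyl, should be held in the hydrogen bond to C4=O, which turns the diketone arm toward the C8a hydroxyl; the 5,6,7-oxygenated flavone is also the stable member of the Wessely–Moser pair, so kinetic and thermodynamic bias both point to 14. Buffered acetic acid should leave the benzyl ether intact, and ring B, whose ortho oxygens are both etherified, cannot compete.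

Step 10
Reactants: 14 2-[2-(benzyloxy)-4,5,6-trimethoxyphenyl]-5,7-dihydroxy-6-methoxy-4H-chromen-4-one
Product: 15 2-[2-(benzyloxy)-4,5,6-trimethoxyphenyl]-5-hydroxy-6,7-dimethoxy-4H-chromen-4-one
Conditions: MeI (1.1 equiv), K2CO3 (1.2 equiv), acetone, rt
Reagents that add atoms: iodomethane, CI
Why: Williamson methylation under weak base: the C7 hydroxyl is the most acidic phenol of 14 (a vinylogous carboxylic acid), whereas the C5 hydroxyl is held in the chelate with C4=O and should stay unmethylated with one equivalent of MeI at room temperature.

Step 11
Reactants: 15 2-[2-(benzyloxy)-4,5,6-trimethoxyphenyl]-5-hydroxy-6,7-dimethoxy-4H-chromen-4-one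
Product: 16 5-hydroxy-2-(6-hydroxy-2,3,4-trimethoxyphenyl)-6,7-dimethoxy-4H-chromen-4-one (5,6'-dihydroxy-6,7,2',3',4'-pentamethoxyflavone)
Conditions: H2 (1 atm), Pd/C (10% Pd on carbon), EtOAc–MeOH, rt
Reagents that add atoms: none
Why: Hydrogenolysis of the aryl benzyl ether over palladium; the conditions are neutral, so the freed C6' hydroxyl has no opportunity to reopen and re-close the pyranone. The methyl ethers and the C2=C3 bond of the flavone should not be affected at 1 atm.

## Compound list

1 | 3,4,5-trimethoxyphenol | COc1cc(O)cc(OC)c1OC | starting material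
2 | 1-(2-hydroxy-4,5,6-trimethoxyphenyl)ethan-1-one | CC(=O)c1c(O)cc(OC)c(OC)c1OC | intermediate
3 | 1-[2-(benzyloxy)-4,5,6-trimethoxyphenyl]ethan-1-one | CC(=O)c1c(OCc2ccccc2)cc(OC)c(OC)c1OC | intermediate
4 | 1-[2-(benzyloxy)-4,5,6-trimethoxyphenyl]butane-1,3-dione | CC(=O)CC(=O)c1c(OCc2ccccc2)cc(OC)c(OC)c1OC | intermediate
5 | methyl 2-methoxyacetate | COCC(=O)OC | starting material
6 | 1-[2-(benzyloxy)-4,5,6-trimethoxyphenyl]-6-methoxyhexane-1,3,5-trione | COCC(=O)CC(=O)CC(=O)c1c(OCc2ccccc2)cc(OC)c(OC)c1OC | intermediate
7 | 2-[2-(benzyloxy)-4,5,6-trimethoxyphenyl]-6-(methoxymethyl)-4H-pyran-4-one | COCc1cc(=O)cc(-c2c(OCc3ccccc3)cc(OC)c(OC)c2OC)o1 | intermediate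
8 | rac-2-{6-[2-(benzyloxy)-4,5,6-trimethoxyphenyl]-4-oxo-4H-pyran-2-yl}-2-methoxyacetic acid | COC(C(=O)O)c1cc(=O)cc(-c2c(OCc3ccccc3)cc(OC)c(OC)c2OC)o1 | intermediate
9 | potassium methyl malonate (potassium 3-methoxy-3-oxopropanoate) | COC(=O)CC(=O)[O-].[K+] | starting material
10 | rac-2-{6-[2-(benzyloxy)-4,5,6-trimethoxyphenyl]-4-oxo-4H-pyran-2-yl}-1-(1H-imidazol-1-yl)-2-methoxyethan-1-one | COC(C(=O)n1ccnc1)c1cc(=O)cc(-c2c(OCc3ccccc3)cc(OC)c(OC)c2OC)o1 | intermediate
11 | rac-methyl 4-{6-[2-(benzyloxy)-4,5,6-trimethoxyphenyl]-4-oxo-4H-pyran-2-yl}-4-methoxy-3-oxobutanoate | COC(=O)CC(=O)C(OC)c1cc(=O)cc(-c2c(OCc3ccccc3)cc(OC)c(OC)c2OC)o1 | intermediate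
12 | rac-methyl 9-[2-(benzyloxy)-4,5,6-trimethoxyphenyl]-4-methoxy-3,5,7,9-tetraoxononanoate | COC(=O)CC(=O)C(OC)C(=O)CC(=O)CC(=O)c1c(OCc2ccccc2)cc(OC)c(OC)c1OC | intermediate
13 | 1-[2-(benzyloxy)-4,5,6-trimethoxyphenyl]-3-(2,4,6-trihydroxy-3-methoxyphenyl)propane-1,3-dione | COc1c(O)cc(O)c(C(=O)CC(=O)c2c(OCc3ccccc3)cc(OC)c(OC)c2OC)c1O | intermediate
14 | 2-[2-(benzyloxy)-4,5,6-trimethoxyphenyl]-5,7-dihydroxy-6-methoxy-4H-chromen-4-one | COc1c(O)cc2oc(-c3c(OCc4ccccc4)cc(OC)c(OC)c3OC)cc(=O)c2c1O | intermediate
15 | 2-[2-(benzyloxy)-4,5,6-trimethoxyphenyl]-5-hydroxy-6,7-dimethoxy-4H-chromen-4-one | COc1cc2oc(-c3c(OCc4ccccc4)cc(OC)c(OC)c3OC)cc(=O)c2c(O)c1OC | intermediate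
16 | 5-hydroxy-2-(6-hydroxy-2,3,4-trimethoxyphenyl)-6,7-dimethoxy-4H-chromen-4-one | COc1cc(O)c(-c2cc(=O)c3c(O)c(OC)c(OC)cc3o2)c(OC)c1OC | target

## Step count and risks

Total step count: 11. Longest linear sequence: 11 steps (1 to 16); 5 and 9 are purchased.

**Step 8 (key step).** The polyenolate of 12 may close by aldol condensation (C8 onto C4, or C3 onto C7) to resorcylate-type benzenes, or the ester may be saponified before C4a reaches it. The chain has more ketone acceptors than the triketo esters on which the Claisen preference is established. Fallback: a chalcone route that sets out from 1 and 2 and comes back to the route at 15. Phenol 1 is benzylated (BnBr, K2CO3, DMF) to 5-(benzyloxy)-1,2,3-trimethoxybenzene F1. Vilsmeier–Haack formylation (POCl3, DMF) at the only free type of position gives 2-(benzyloxy)-4,5,6-trimethoxybenzaldehyde F2. Claisen–Schmidt condensation of F2 with 2 (KOH, EtOH) gives (E)-3-[2-(benzyloxy)-4,5,6-trimethoxyphenyl]-1-(2-hydroxy-4,5,6-trimethoxyphenyl)prop-2-en-1-one F3. I2 (cat.) in DMSO at 130 °C closes and dehydrogenates it to 2-[2-(benzyloxy)-4,5,6-trimethoxyphenyl]-5,6,7-trimethoxy-4H-chromen-4-one F4 (the flavone also met as A9). MgI2·OEt2 in THF cleaves only the methyl ether peri to the carbonyl and gives 15, after which step 11 follows.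

**Step 6.** The acid 8 is a vinylogous β-keto acid and may lose CO2 during acidification and isolation; proton transfer from the acidic α-position of the carboxylate to unreacted anion may also hold back conversion. Fallback: from 7 directly to 11, bypassing 8 and 10. The lateral lithium anion of 7 (2 equiv, LiN(iPr)2, THF, −78 °C) is C-acylated with methyl malonyl chloride, the second equivalent taking up the acidic proton of the β-keto ester. If the acid chloride is first deprotonated to (methoxycarbonyl)ketene, the anion adds to the ketene carbon and reaches the same enolate. No new isolated compound is involved.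

**Step 7.** The imidazolide 10 has an α-hydrogen flanked by the pyranone, the methoxyl and the acyl group; enolization to a ketene and self-condensation may outrun C-acylation of the magnesium malonate. Fallback: Oikawa–Yonemitsu homologation, setting out from 8 and coming back at 11. Acid 8 is coupled with Meldrum's acid (DCC, DMAP, CH2Cl2, 0 °C) to rac-5-(2-{6-[2-(benzyloxy)-4,5,6-trimethoxyphenyl]-4-oxo-4H-pyran-2-yl}-2-methoxyacetyl)-2,2-dimethyl-1,3-dioxane-4,6-dione F5, which in refluxing MeOH opens by way of the acylketene to 11.

**Step 9.** Closure through the C5 oxygen may compete with closure through the C8a oxygen, because the two ortho hydroxyls of 13 differ only in the neighbouring methoxyl. Stronger acid to force equilibration would cost the benzyl ether and expose ring B to the reopening described earlier. Fallback: a separate-and-recycle loop that sets out from 13 and comes back at 13. The closure is run as in step 9 and the regioisomer 2-[2-(benzyloxy)-4,5,6-trimethoxyphenyl]-5,7-dihydroxy-8-methoxy-4H-chromen-4-one F6 is separated from 14. Its pyranone ring is reopened by alkaline fission stopped at the diketone stage (aq. KOH, pyridine, warm), and acidification returns 13 for another pass. Should the bias prove to favour the wrong oxygen outright, the chalcone route described for step 8 bypasses the question.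

## Further compounds

F1 | step 8 | 5-(benzyloxy)-1,2,3-trimethoxybenzene | COc1cc(OCc2ccccc2)cc(OC)c1OC
F2 | step 8 | 2-(benzyloxy)-4,5,6-trimethoxybenzaldehyde | O=Cc1c(OCc2ccccc2)cc(OC)c(OC)c1OC
F3 | step 8 | (E)-3-[2-(benzyloxy)-4,5,6-trimethoxyphenyl]-1-(2-hydroxy-4,5,6-trimethoxyphenyl)prop-2-en-1-one | COc1cc(O)c(C(=O)/C=C/c2c(OCc3ccccc3)cc(OC)c(OC)c2OC)c(OC)c1OC
F4 | step 8 | 2-[2-(benzyloxy)-4,5,6-trimethoxyphenyl]-5,6,7-trimethoxy-4H-chromen-4-one | COc1cc2oc(-c3c(OCc4ccccc4)cc(OC)c(OC)c3OC)cc(=O)c2c(OC)c1OC
F0 | step 6 | none | none
F5 | step 7 | rac-5-(2-{6-[2-(benzyloxy)-4,5,6-trimethoxyphenyl]-4-oxo-4H-pyran-2-yl}-2-methoxyacetyl)-2,2-dimethyl-1,3-dioxane-4,6-dione | COC(C(=O)C1C(=O)OC(C)(C)OC1=O)c1cc(=O)cc(-c2c(OCc3ccccc3)cc(OC)c(OC)c2OC)o1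
F6 | step 9 | 2-[2-(benzyloxy)-4,5,6-trimethoxyphenyl]-5,7-dihydroxy-8-methoxy-4H-chromen-4-one | COc1c(O)cc(O)c2c(=O)cc(-c3c(OCc4ccccc4)cc(OC)c(OC)c3OC)oc12
A1 | alternative 1 | 6'-hydroxy-5,6,7,2',3',4'-hexamethoxyflavone | COc1cc(O)c(-c2cc(=O)c3c(OC)c(OC)c(OC)cc3o2)c(OC)c1OC
A2 | alternative 1 | 5,6,7-trimethoxy-2-(methoxyethynyl)-4H-chromen-4-one | COC#Cc1cc(=O)c2c(OC)c(OC)c(OC)cc2o1
A3 | alternative 1 | pentacarbonyl[methoxy(1-methoxyethenyl)carbene]chromium | COC(=C)C(OC)=[Cr].[C-]#[O+].[C-]#[O+].[C-]#[O+].[C-]#[O+].[C-]#[O+]
A4 | alternative 2 | 1-[2-(benzyloxy)-4,5,6-trimethoxyphenyl]-3-(2,3-dihydroxy-4-methoxyphenyl)propane-1,3-dione | COc1ccc(C(=O)CC(=O)c2c(OCc3ccccc3)cc(OC)c(OC)c2OC)c(O)c1O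
A5 | alternative 2 | 1-[2-(benzyloxy)-4,5,6-trimethoxyphenyl]-3-(4-methoxy-5,6-dioxocyclohexa-1,3-dien-1-yl)propane-1,3-dione | COC1=CC=C(C(=O)CC(=O)c2c(OCc3ccccc3)cc(OC)c(OC)c2OC)C(=O)C1=O
A6 | alternative 2 | 6'-(benzyloxy)-5,6-dihydroxy-7,2',3',4'-tetramethoxyflavone | COc1cc2oc(-c3c(OCc4ccccc4)cc(OC)c(OC)c3OC)cc(=O)c2c(O)c1O
A7 | alternative 3 | 2-iodo-3,4,5-trimethoxyphenol | COc1cc(O)c(I)c(OC)c1OC
A8 | alternative 3 | 1-(benzyloxy)-2-ethynyl-3,4,5-trimethoxybenzene | C#Cc1c(OCc2ccccc2)cc(OC)c(OC)c1OC
A9 | alternative 3 | 6'-(benzyloxy)-5,6,7,2',3',4'-hexamethoxyflavone | COc1cc2oc(-c3c(OCc4ccccc4)cc(OC)c(OC)c3OC)cc(=O)c2c(OC)c1OC
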